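The rate constants come from no measurement.

Treat this flask as a gas feed running into a substrate that consumes it.

substrate 15 mM; gas phase 0.61 mM (held); time 5.0 min

    gas phase ⇌ dissolved gas, rate k1*(csat - [dissolved gas]) (k1 = 14 min⁻¹, csat = 0.61 mM)
    substrate + dissolved gas → target (k2 = 870 M⁻¹ min⁻¹)
    target ⇌ isomer of the product (K3 = 1.2, k3 = 0.12 min⁻¹)
    crystals ⇌ target, rate k4*(cs4 - [target]) while solid is left; crystals form when [target] > cs4 (cs4 = 2.9 mM, k4 = 18 min⁻¹)

- amount of target and crystals together at 5.0 min, in percent of the substrate charged
- the change that raises the amount of target and crystals together at 5.0 min, in percent of the substrate charged most ("none" if none brings more than 2 percentage points) (gamma / eta / beta / theta / none)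
- amount of target and crystals together at 5.0 min, in percent of the substrate charged, after gamma

- gamma: doubling the solubility in step 4, all else as stated
- eta: doubling the dissolution coefficient of step 4, all else as stated
- beta: doubling the saturation concentration of gas phase, all else as stated
- theta: doubling the transfer coefficient of step 1, all else as stated

- amounts and yields of target count crystals too
- given per volume of solution although it is solid: crystals
- at the start none of the gas is dissolved
- run time (flask): 5.0 min

In our reckoning, dissolved gas in the flask relaxes in 0.0370 min, far shorter than the run, so we hold it where transfer delivers what the reaction takes. That reaction is pseudo-first-order in dissolved gas. One quantity carries the balance: the crossover concentration, the transfer coefficient over the rate constant, which is the c(substrate) at which reaction removes dissolved gas as readily as transfer refills it, 16.1 mM. Then c(dissolved gas) = 0.61 mM/(1 + c(substrate)/16.1 mM). With the delivery 8.54 mM min⁻¹, substrate reaches a level c at (cx·ln(charge/c) + charge − c)/delivery, where cx is the crossover concentration.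

| c(substrate) | c(dissolved gas) | reached at |
|---|---|---|
| 15 mM | 0.316 mM | start |
| 7.50 mM | 0.416 mM | 2.18 min |
| 3.75 mM | 0.495 mM | 3.93 min |
| 1.88 mM | 0.546 mM | 5.46 min |

None of the gas is dissolved at the start, but once it has relaxed, the first row puts it at about half of saturation. Down the last column, the second halving takes 1.75 min, less than the first. The asked time falls between the last two rows, and two passes of the time formula give c(substrate) = 2.35 mM.

Target passes its solubility near 0.704 min, earlier than the asked time. We therefore hold dissolved target at solubility, and the isomer climbs to 1.37 mM. That leaves 75.2%. In this reckoning gamma doubles the isomer, giving 66.1%. Beta doubles the delivery at the same crossover, theta doubles both, and eta touches neither, so we choose beta.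

The forecast, “Gas transfer is partly limiting, so I use quasi-steady dissolved gas.”, gives 75.2%, beta and 68.5%; its gamma figure stands above ours.

The flask gives 75.2%, 68.2% after gamma, and beta as the best change, worth 14 percentage points. Of the charge, 84.1% went through the reaction with the gas, and the isomer holds 8.82% at 5.00 min. With the crossover, the substrate then standing, 15.9%, gives 0.531 mM of dissolved gas, and the flask reads 0.529 mM. In the neighbouring flask, the same charge read at 80 s, substrate stands at 68.0%, the crossover gives 0.373 mM, and dissolved gas reads 0.371 mM.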